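**Assumption:** the target is the (R)-lavandulyl enantiomer (CIP assignment from the given SMILES); (−)-sparteine, ClCH2Bpin and the Weinreb phosphonate are taken as catalogue reagents.

## Retrosynthetic overview

1. No rings are formed; both benzene rings are purchased (5-methoxyresorcinol and 2,4-dihydroxybenzaldehyde).
2. The chalcone is not made by Claisen–Schmidt condensation: the aryl–C(=O) bond is cut instead, as A-ring aryllithium plus an (E)-cinnamoyl Weinreb amide, then global MOM removal.
3. The lavandulyl group is not introduced as a lavandulyl electrophile: the isopropenyl–C* bond comes from a stereoretentive Zweifel olefination of a secondary boronic ester.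
4. Key step: the C*–CH2Ar bond and the stereocenter are made together by sparteine-controlled lithiation–borylation of an achiral homoprenyl carbamate with an ArCH2Bpin.
5. ArCH2Bpin comes from ortho-lithiation of bis-MOM 5-methoxyresorcinol and ClCH2Bpin homologation.

## Route

**Step 1**
Reactants: 1 (5-methoxyresorcinol), 2 (chloromethyl methyl ether, MOMCl)
Product: 3, 1-methoxy-3,5-bis(methoxymethoxy)benzene
Conditions: NaH, MOMCl, DMF, 0 °C → rt
Reagents that add atoms: MOMCl, COCCl
Why: Williamson-type O-alkylation of both phenoxides installs MOM groups that later act as ortho-directing groups.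

**Step 2**
Reactants: 3, 4 (2-(chloromethyl)-4,4,5,5-tetramethyl-1,3,2-dioxaborolane, ClCH2Bpin)
Product: 5, 2-[2,6-bis(methoxymethoxy)-4-methoxybenzyl]-4,4,5,5-tetramethyl-1,3,2-dioxaborolane
Conditions: n-BuLi, THF, 0 °C → rt, 1 h; then 4, −78 °C → rt (warm to 50 °C if migration is slow)
Reagents that add atoms: ClCH2Bpin, ClCB1OC(C)(C)C(C)(C)O1
Why: Directed ortho-metalation occurs at the C–H flanked by both OMOM groups, and the aryl "ate" complex undergoes a Matteson-type 1,2-aryl shift with loss of chloride to give the benzyl boronate.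

**Step 3**
Reactants: 6 (4-methylpent-3-en-1-ol), 7 (N,N-diisopropylcarbamoyl chloride)
Product: 8, 4-methylpent-3-en-1-yl N,N-diisopropylcarbamate
Conditions: i-Pr2NCOCl, Et3N, DMAP (cat.), CH2Cl2, reflux
Reagents that add atoms: N,N-diisopropylcarbamoyl chloride, CC(C)N(C(C)C)C(=O)Cl
Why: Simple O-carbamoylation gives the Hoppe carbamate that directs α-lithiation and later serves as the leaving group.

**Step 4 (key step)**
Reactants: 8 (carbamate), 5 (benzyl boronate)
Product: 9, 2-[(2R)-1-[2,6-bis(methoxymethoxy)-4-methoxyphenyl]-5-methylhex-4-en-2-yl]-4,4,5,5-tetramethyl-1,3,2-dioxaborolane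
Conditions: 8, s-BuLi, (−)-sparteine, Et2O, −78 °C, 5 h; then 5, −78 °C, 1 h; then reflux, 16 h
Reagents that add atoms: none beyond the two reactants (5 supplies ArCH2 and Bpin: COCOc1cc(OC)cc(OCOC)c1CB1OC(C)(C)C(C)(C)O1)
Why: Hoppe–Aggarwal lithiation–borylation: (−)-sparteine-directed removal of the pro-S α-H gives the (S)-α-lithio carbamate, which captures 5 with retention, and the benzyl group then migrates from B to C anti to the departing carbamate (inversion), setting the single stereocenter as (R).

**Step 5**
Reactants: 9, 10 (2-bromopropene)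
Product: 11, 5-methoxy-1,3-bis(methoxymethoxy)-2-[(2R)-5-methyl-2-(prop-1-en-2-yl)hex-4-en-1-yl]benzene (the (R)-lavandulyl arene)
Conditions: 2-bromopropene, t-BuLi (2 equiv), Et2O, −78 °C; add 9 in THF, −78 °C; I2, MeOH, −78 °C; NaOMe, MeOH, −78 °C → rt
Reagents that add atoms: 2-bromopropene (as isopropenyllithium), C=C(C)Br
Why: Zweifel olefination: iodination of the isopropenyl boronate complex triggers 1,2-migration of the secondary alkyl group with retention, and methoxide-induced anti-elimination of B/I gives the 1,1-disubstituted alkene, so (R)-C–B becomes (R)-C–isopropenyl.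

**Step 6**
Reactants: 12 (2,4-dihydroxybenzaldehyde), 2 (MOMCl)
Product: 13, 2,4-bis(methoxymethoxy)benzaldehyde
Conditions: MOMCl, K2CO3, acetone, reflux
Reagents that add atoms: MOMCl, COCCl
Why: Phenol O-alkylation protects both hydroxyls (including the H-bonded 2-OH) as base-stable MOM ethers.

**Step 7**
Reactants: 13, 14 (diethyl [2-(methoxy(methyl)amino)-2-oxoethyl]phosphonate)
Product: 15, (E)-3-[2,4-bis(methoxymethoxy)phenyl]-N-methoxy-N-methylprop-2-enamide
Conditions: 14, NaH, THF, 0 °C → rt
Reagents that add atoms: phosphonate 14, CCOP(=O)(OCC)CC(=O)N(C)OC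
Why: Horner–Wadsworth–Emmons olefination with a stabilized phosphonate gives the (E)-enamide selectively.

**Step 8**
Reactants: 11, 15
Product: 16, (E)-3-[2,4-bis(methoxymethoxy)phenyl]-1-[6-methoxy-2,4-bis(methoxymethoxy)-3-[(2R)-5-methyl-2-(prop-1-en-2-yl)hex-4-en-1-yl]phenyl]prop-2-en-1-one (tetra-MOM kuraridin)
Conditions: 11, n-BuLi, TMEDA, THF, 0 °C, 1 h; then 15, −78 → 0 °C; aq. NH4Cl
Reagents that add atoms: Weinreb amide 15, COCOc1ccc(/C=C/C(=O)N(C)OC)c(OCOC)c1
Why: Directed ortho-metalation at the ring C–H flanked by OMe and OMOM (the two open positions are equivalent) followed by Weinreb ketone synthesis, where the chelated tetrahedral intermediate stops over-addition and keeps the (E)-enone; the stereocenter is not acidic under these conditions.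

**Step 9**
Reactants: 16
Product: 17, kuraridin
Conditions: 3 M aq. HCl, MeOH, rt (Ar, dark), quench at full conversion
Reagents that add atoms: none
Why: Acid-catalysed acetal methanolysis removes all four phenolic MOM groups under mild conditions that the same A-ring pattern with a prenyl side chain is known to tolerate, and the stereocenter is not involved.

## Compound list

1 | 5-methoxyresorcinol | COc1cc(O)cc(O)c1 | starting material
2 | chloromethyl methyl ether (MOMCl) | COCCl | starting material
3 | 1-methoxy-3,5-bis(methoxymethoxy)benzene | COCOc1cc(OC)cc(OCOC)c1 | intermediate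
4 | 2-(chloromethyl)-4,4,5,5-tetramethyl-1,3,2-dioxaborolane | ClCB1OC(C)(C)C(C)(C)O1 | starting material
5 | 2-[2,6-bis(methoxymethoxy)-4-methoxybenzyl]-4,4,5,5-tetramethyl-1,3,2-dioxaborolane | COCOc1cc(OC)cc(OCOC)c1CB1OC(C)(C)C(C)(C)O1 | intermediate
6 | 4-methylpent-3-en-1-ol | CC(C)=CCCO | starting material
7 | N,N-diisopropylcarbamoyl chloride | CC(C)N(C(C)C)C(=O)Cl | starting material
8 | 4-methylpent-3-en-1-yl N,N-diisopropylcarbamate | CC(C)=CCCOC(=O)N(C(C)C)C(C)C | intermediate
9 | 2-[(2R)-1-[2,6-bis(methoxymethoxy)-4-methoxyphenyl]-5-methylhex-4-en-2-yl]-4,4,5,5-tetramethyl-1,3,2-dioxaborolane | CC1(C)OB(OC1(C)C)[C@H](CC=C(C)C)Cc1c(OCOC)cc(OC)cc1OCOC | intermediate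
10 | 2-bromopropene | C=C(C)Br | starting material
11 | 5-methoxy-1,3-bis(methoxymethoxy)-2-[(2R)-5-methyl-2-(prop-1-en-2-yl)hex-4-en-1-yl]benzene | C=C(C)[C@H](CC=C(C)C)Cc1c(OCOC)cc(OC)cc1OCOC | intermediate
12 | 2,4-dihydroxybenzaldehyde | O=Cc1ccc(O)cc1O | starting material
13 | 2,4-bis(methoxymethoxy)benzaldehyde | COCOc1ccc(C=O)c(OCOC)c1 | intermediate
14 | diethyl [2-(methoxy(methyl)amino)-2-oxoethyl]phosphonate | CCOP(=O)(OCC)CC(=O)N(C)OC | starting material
15 | (E)-3-[2,4-bis(methoxymethoxy)phenyl]-N-methoxy-N-methylprop-2-enamide | COCOc1ccc(/C=C/C(=O)N(C)OC)c(OCOC)c1 | intermediate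
16 | tetra-MOM kuraridin, (E)-enone, (R)-lavandulyl | C=C(C)[C@H](CC=C(C)C)Cc1c(OCOC)cc(OC)c(C(=O)/C=C/c2ccc(OCOC)cc2OCOC)c1OCOC | intermediate
17 | kuraridin | C=C(C)[C@H](CC=C(C)C)Cc1c(O)cc(OC)c(C(=O)/C=C/c2ccc(O)cc2O)c1O | target

## Summary

Total steps: 9. Longest linear sequence: 6 (Steps 1 → 2 → 4 → 5 → 8 → 9).

Three steps most likely to fail, with fallbacks:

- **Step 4 (lithiation–borylation).** Risks are incomplete migration of the hindered benzyl boronate or eroded er. Fallback: set the stereocenter by auxiliary control instead. Acylate (R)-4-benzyl-2-oxazolidinone with the 3-arylpropanoic acid (from lithiated 3 + DMF, Wittig, conjugate reduction), carry out Evans prenylation (NaHMDS, prenyl bromide), then convert the imide carbonyl to the isopropenyl group (Weinreb amide, MeMgBr, Petasis/Tebbe methylenation).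
- **Step 8 (aryllithium acylation).** Risks are lateral (benzylic) lithiation, conjugate addition, or base-induced breakdown of the Weinreb amide by the hindered aryllithium. Fallback: acylate the aryllithium with N-methoxy-N-methylacetamide to give the acetophenone, then form the enone by Claisen–Schmidt condensation with aldehyde 13 (KOH, EtOH).
- **Step 9 (global deprotection).** Risks are cyclisation to the flavanone (kurarinone), acid-induced chroman formation, or alkene migration in the lavandulyl group. Fallback: change the protecting-group strategy to SEM ethers on all four phenols (SEMCl in Steps 1 and 6, same ortho-directing role) and unmask with fluoride (TBAF or CsF, DMF) so no Brønsted acid is used; any flavanone formed is reopened with KOH/MeOH followed by cold acidification.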